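## Retrosynthetic overview
1. Ring C is closed last. O1–C2 is cut back to an open 2'-hydroxychalcone, and the closure (the chalcone isomerase step) is run as a catalytic enantioselective oxa-Michael addition on the unactivated enone. C-2 (S) is therefore set in the ring-forming event itself, with no auxiliary, activating ester or resolution.
2. In that chalcone only the hydroxyl next to the prenyl group is free (MOM on the other two). This forces the 8-prenyl flavanone and excludes the 6-prenyl isomer. The MOM groups are removed in the same flask.
3. The chalcone comes from a Claisen–Schmidt union of a C-prenylated phloroacetophenone with 2,2-dimethylchroman-6-carbaldehyde.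
4. Ring D is made first, in one flask, from 4-hydroxybenzaldehyde and isoprene: aromatic prenylation, then cyclisation of the o-prenylphenol onto its protonated alkene.
5. Ring order: D, then C. Rings A and B are bought (A = phloroglucinol ring, B = aryl ring at C-2, C = pyranone, D = dimethyldihydropyran).

The catalyst of step 5 is used as the enantiomer that delivers the (2S) product. The sense is read on an aliquot of 11 by chiral HPLC and CD (positive band near 330 nm, negative near 290 nm for 2S).

## Route

Step 1
Reactants: 1 4-hydroxybenzaldehyde; 2 isoprene (2-methylbuta-1,3-diene)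
Product: 4 2,2-dimethylchroman-6-carbaldehyde, via 4-hydroxy-3-prenylbenzaldehyde 3 (not isolated)
Conditions: isoprene (2.5 equiv, slow addition), 85 % H3PO4, xylene, 35 → 60 °C, 16 h
Reagents that add atoms: isoprene (compound 2), C=CC(C)=C
Why: Friedel–Crafts prenylation by the dimethylallyl cation from protonated isoprene goes to C-3, the position to which both the hydroxyl (ortho) and the formyl group (meta) direct, and the o-prenylphenol 3 then closes by Markovnikov protonation of its alkene and capture of the tertiary cation by the phenol oxygen (intramolecular hydroalkoxylation), which is how the plant is thought to build ring D; no stereocentre is formed.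

Step 2
Reactants: 5 2,4,6-trihydroxyacetophenone (phloroacetophenone); 6 prenyl bromide (1-bromo-3-methylbut-2-ene)
Product: 7 2,4,6-trihydroxy-3-(3-methylbut-2-en-1-yl)acetophenone
Conditions: prenyl bromide (1.0 equiv), KOH (1.0 equiv), H2O, 0 °C → rt, 3 h; then dilute HCl to pH 4
Reagents that add atoms: prenyl bromide (compound 6), CC(C)=CCBr
Why: This is C-alkylation of an ambident phloroglucinol phenoxide (aromatic prenylation, SN2 on the allylic bromide), in which water hydrogen-bonds the oxygen so that carbon reacts, the two open ring positions are equivalent so only one mono-C-prenyl isomer exists, and one equivalent of bromide limits diprenylation; no stereocentre is formed.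

Step 3
Reactants: 7 2,4,6-trihydroxy-3-prenylacetophenone; 8 chloromethyl methyl ether (MOMCl)
Product: 9 2-hydroxy-4,6-bis(methoxymethoxy)-3-(3-methylbut-2-en-1-yl)acetophenone
Conditions: MOMCl (2.2 equiv), K2CO3 (3 equiv), acetone, 0 °C → rt, 4 h
Reagents that add atoms: chloromethyl methyl ether (compound 8), COCCl
Why: Williamson-type O-alkylation takes the acidic unchelated 4-OH first and then the less hindered 6-OH, while the 2-OH wedged between prenyl and acetyl stays locked in its hydrogen bond to the carbonyl, so exactly the hydroxyl needed for ring C is left free; no stereocentre is formed.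

Step 4
Reactants: 9 2-hydroxy-4,6-bis(methoxymethoxy)-3-prenylacetophenone; 4 2,2-dimethylchroman-6-carbaldehyde
Product: 10 (E)-3-(2,2-dimethylchroman-6-yl)-1-[2-hydroxy-4,6-bis(methoxymethoxy)-3-(3-methylbut-2-en-1-yl)phenyl]prop-2-en-1-one
Conditions: KOH (10 equiv), EtOH/H2O, 0 °C → rt, 30 h; then cold 1 M citric acid to pH 5; chromatography
Reagents that add atoms: none
Why: In this Claisen–Schmidt condensation (crossed aldol, E1cB dehydration) aldehyde 4 cannot enolise, the MOM ethers, prenyl group and chroman are inert to hydroxide, the conjugated E-alkene is the thermodynamic product, and the chalcone stays open as its phenoxide in strong base; no stereocentre is formed.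

Step 5
Reactants: 10 the (E)-2'-hydroxy-4',6'-bis(methoxymethoxy)-3'-prenylchalcone
Product: 12 euchrenone a16 [(2S)-2-(2,2-dimethylchroman-6-yl)-5,7-dihydroxy-8-(3-methylbut-2-en-1-yl)chroman-4-one], via (2S)-bis-MOM flavanone 11 (not isolated)
Conditions: the appropriate enantiomer of the bifunctional iminophosphorane–thiourea superbase 1-[3,5-bis(trifluoromethyl)phenyl]-3-(3,3-dimethyl-1-{[tris(4-methoxyphenyl)-λ5-phosphanylidene]amino}butan-2-yl)thiourea (10 mol %, made beforehand from the azide and P(4-MeOC6H4)3), PhMe, −20 °C, 36 h (HPLC control, > 97 % conversion); then 3 M HCl in MeOH, 40 °C, 2 h; pH 7 buffer work-up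
Reagents that add atoms: none
Why: Proposed new method: this is a catalytic enantioselective intramolecular oxa-Michael addition (6-endo-trig) on a chalcone with no extra activating group, a small-molecule copy of chalcone isomerase, in which the iminophosphorane (far more basic than a tertiary amine) fully ionises the chelated 2'-OH as in the enzyme, where the 2'-oxyanion is the nucleophile, the thiourea N–H bonds hold the carbonyl oxygen and stabilise the developing enolate, and within this tight chiral ion pair the phenoxide adds to the Si face of C-β to set C-2 as S; the 6'-OMOM group twists the carbonyl out of the ring plane and makes closure favourable, so at −20 °C the retro-reaction (the only path to racemisation) is slow relative to closure, and HCl/MeOH then protonates the base at once and removes both MOM acetals by acetal exchange without touching the prenyl alkene, ring D or C-2; the closest known reaction types are the cinchona-thiourea cyclisation of α-carboxy-activated 2'-hydroxychalcones to flavanones, the moderate-ee cinchona-alkaloid cyclisation of 6'-substituted 2'-hydroxychalcones, and iminophosphorane-superbase oxa-Michael cyclisations onto unactivated enoates.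

## Compound list
1 | 4-hydroxybenzaldehyde | O=Cc1ccc(O)cc1 | starting material
2 | isoprene | C=CC(C)=C | starting material
3 | 4-hydroxy-3-(3-methylbut-2-en-1-yl)benzaldehyde | CC(C)=CCc1cc(C=O)ccc1O | intermediate
4 | 2,2-dimethylchroman-6-carbaldehyde | CC1(C)CCc2cc(C=O)ccc2O1 | intermediate
5 | 2,4,6-trihydroxyacetophenone | CC(=O)c1c(O)cc(O)cc1O | starting material
6 | prenyl bromide | CC(C)=CCBr | starting material
7 | 2,4,6-trihydroxy-3-(3-methylbut-2-en-1-yl)acetophenone | CC(=O)c1c(O)c(CC=C(C)C)c(O)cc1O | intermediate
8 | chloromethyl methyl ether | COCCl | starting material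
9 | 2-hydroxy-4,6-bis(methoxymethoxy)-3-(3-methylbut-2-en-1-yl)acetophenone | CC(=O)c1c(O)c(CC=C(C)C)c(OCOC)cc1OCOC | intermediate
10 | (E)-3-(2,2-dimethylchroman-6-yl)-1-[2-hydroxy-4,6-bis(methoxymethoxy)-3-(3-methylbut-2-en-1-yl)phenyl]prop-2-en-1-one | COCOc1cc(OCOC)c(C(=O)/C=C/c2ccc3c(c2)CCC(C)(C)O3)c(O)c1CC=C(C)C | intermediate
11 | (2S)-2-(2,2-dimethylchroman-6-yl)-5,7-bis(methoxymethoxy)-8-(3-methylbut-2-en-1-yl)chroman-4-one | CC(C)=CCc1c(OCOC)cc(OCOC)c2c1O[C@H](c1ccc3c(c1)CCC(C)(C)O3)CC2=O | intermediate
12 | euchrenone a16, (2S)-2-(2,2-dimethylchroman-6-yl)-5,7-dihydroxy-8-(3-methylbut-2-en-1-yl)chroman-4-one | CC(C)=CCc1c(O)cc(O)c2c1O[C@H](c1ccc3c(c1)CCC(C)(C)O3)CC2=O | target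

## Step count and risks
Total step count: 5.
Longest linear sequence: 4 steps (5 → 7 → 9 → 10 → 12). Step 1 is a one-step side branch.

**Most likely to fail, first: step 5.**
- High enantioselectivity has not been shown for an unactivated chalcone.
- The nucleophilic oxygen is crowded by the prenyl group.
- Any 10 left at the acid stage would lose its MOM groups and close without regio- or stereocontrol.

The fallback keeps the same ring closure but moves the stereochemical decision to a resolution. It sets out from 10. NaOAc in refluxing EtOH closes ring C to the racemic bis-MOM flavanone F1. A Noyori–Ikariya asymmetric transfer hydrogenation then acts as a kinetic resolution: RuCl(p-cymene)[(R,R)-TsDPEN] (1 mol %), HCO2H/Et3N, EtOAc, rt, stopped near 52 % conversion. It reduces the (2R)-ketone to the cis-(2R,4R)-flavan-4-ol F2 and leaves the (2S)-ketone. This is separated on silica, so the fallback comes back to the route at 11, now isolated. The HCl/MeOH half of step 5 follows unchanged.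

**Second: step 1.**
- The formyl group deactivates the ring towards the prenyl cation.
- Isoprene oligomerises in acid, so 30–40 % yield is the realistic range.

The fallback reverses the order of ring D formation and formyl introduction. It sets out from 2. With commercial phenol under the same H3PO4 conditions, 2 gives 2,2-dimethylchroman F3 by the same prenylation/cyclisation on a much more nucleophilic ring. A Rieche formylation (Cl2CHOMe, TiCl4, CH2Cl2, 0 °C), para to the ring oxygen, then comes back to the route at 4.

**Third: step 2.**
- Mono-C-prenylation competes with diprenylation and O-alkylation, so 35–50 % yield is expected.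

The fallback replaces direct C-alkylation by O-allylation and sigmatropic transfer. It sets out from 5. A Tsuji–Trost etherification (Pd(PPh3)4 at 2 mol %, methyl 2-methylbut-3-en-2-yl carbonate, THF, 0 °C) acts on the most acidic 4-OH and gives the tertiary 1,1-dimethylallyl ether F4. An aromatic Claisen rearrangement (PhMe, 110 °C) moves the group, with allyl inversion, to either of the two equivalent ortho carbons. This comes back to the route at 7.

## Further compounds
F1 | step 5 | racemic 2-(2,2-dimethylchroman-6-yl)-5,7-bis(methoxymethoxy)-8-(3-methylbut-2-en-1-yl)chroman-4-one | CC(C)=CCc1c(OCOC)cc(OCOC)c2c1OC(c1ccc3c(c1)CCC(C)(C)O3)CC2=O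
F2 | step 5 | (2R,4R)-2-(2,2-dimethylchroman-6-yl)-5,7-bis(methoxymethoxy)-8-(3-methylbut-2-en-1-yl)chroman-4-ol | CC(C)=CCc1c(OCOC)cc(OCOC)c2c1O[C@@H](c1ccc3c(c1)CCC(C)(C)O3)C[C@H]2O
F3 | step 1 | 2,2-dimethylchroman | CC1(C)CCc2ccccc2O1
F4 | step 2 | 1-[2,6-dihydroxy-4-(2-methylbut-3-en-2-yloxy)phenyl]ethan-1-one | CC(=O)c1c(O)cc(OC(C)(C)C=C)cc1O
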